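(The readings stem from a simulated flask from invented constants, noise included.)

Wednesday's flask holds half the L of Saturday's, yet between its last two readings it makes G faster than Saturday's flask does. In each flask E and Q combine to G, with L as catalyst.

| flask | E | Q | L | G | time |
|---|---|---|---|---|---|
| Saturday's | 0.800 M | 1.20 M | 0.00160 M |  |  |
| Wednesday's | 0.800 M | 1.20 M | 8.00 × 10⁻⁴ M |  |  |
| Friday's | 1.20 M | 1.20 M | 0.00160 M |  |  |
| Sunday's | 0.800 M | 1.20 M | 0.00160 M | 0.240 M |  |
| Thursday's | 0.800 M | 1.20 M | 0.00160 M |  | 220 h |

| run | time / h | [G] / M |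
|---|---|---|
| Saturday's run | 2.4 | 0.1124 |
| Saturday's run | 7.4 | 0.2671 |
| Saturday's run | 14 | 0.3924 |
| Saturday's run | 22 | 0.4651 |
| Saturday's run | 32 | 0.5121 |
| Saturday's run | 43 | 0.5413 |
| Saturday's run | 55 | 0.5651 |
| Wednesday's run | 2.4 | 0.0677 |
| Wednesday's run | 7.4 | 0.1779 |
| Wednesday's run | 14 | 0.2840 |
| Wednesday's run | 22 | 0.3625 |
| Wednesday's run | 32 | 0.4254 |
| Wednesday's run | 43 | 0.4639 |
| Wednesday's run | 55 | 0.4972 |
| Friday's run | 2.4 | 0.1505 |
| Friday's run | 7.4 | 0.3598 |
| Friday's run | 14 | 0.5116 |
| Friday's run | 22 | 0.6058 |
| Friday's run | 32 | 0.6603 |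
| Friday's run | 43 | 0.7000 |
| Friday's run | 55 | 0.7322 |
| Sunday's run | 2.4 | 0.3476 |
| Sunday's run | 7.4 | 0.4909 |
| Sunday's run | 14 | 0.5883 |
| Sunday's run | 22 | 0.6519 |
| Sunday's run | 32 | 0.6958 |
| Sunday's run | 43 | 0.7238 |
| Sunday's run | 55 | 0.7476 |

(standard deviation of a reading: 0.002 M)

- Overall: E + Q -> G, with L as catalyst.
- Constant volume, constant temperature.
- Bound and free are read together.
- An order is taken over about fifteen percent of the charge, up and down.

- order of the initial rate in [L], near the charge of the Saturday's run, the rate being that where two percent of its E are G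
- order of the initial rate in [E], near the charge of the Saturday's run, the rate being that where two percent of its E are G (one fixed amount of G, the same in the runs compared)
- G in the Thursday's run at 220 h, as a share of the E charged

1. We start with a balance. E is charged in the smaller amount in Saturday's flask, so it is the limiting reagent. Each G made uses one E and one Q, so c(E) and c(Q) both fall by the G made. In Saturday's flask c(Q) − c(E) stays at 0.400 M.

2. A rate constant is a rate divided by the concentrations in its rate law. We define the tail constant as the G gained per hour between the last two readings, divided by c(E)·c(Q) at the midpoint of that stretch. It is 0.0124 M⁻¹ h⁻¹ in Saturday's flask and 0.0121 M⁻¹ h⁻¹ in Wednesday's, close together despite the different L charges.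

3. Sunday's flask started with G in it, so G made is the reading minus that charge. Its tail constant is 0.00925 M⁻¹ h⁻¹, smaller than Saturday's, a reading with a scatter of about 11.9%. We carry Sunday's tail constant, the late rate per c(E)·c(Q), as our value for a route that needs no L.

4. Thursday's flask has Saturday's charge, so we continue from Saturday's last reading, where c(E) is 0.235 M. If that route carries the rest of Thursday's flask, then with the gap fixed ln(c(Q)/c(E)) climbs in a straight line, with slope equal to Sunday's tail constant times the gap. Over the remaining 165 h it climbs by 0.611. On this reckoning c(E) comes to 0.101 M, so our estimate is 87.4%.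

5. Early on, we write the rate as a part proportional to L plus the tail rate, so the order in L is the share of the rate that goes through L. At two percent turned in Saturday's flask, the tail rate is 8.59 mM h⁻¹. Against Saturday's mean rate over its first reading, that gives an order of 0.817.

6. The forecast gives 0.76 in L, 0.75 in E and 80% for Thursday, less than our estimate: “Allowing for a slow tail, I expect Thursday's run to reach about 0.64 M, or 80%, with real uncertainty.”

7. The flask gives 0.83 in L, 0.84 in E and 87.3% for Thursday.

    L + E ⇌ LE, settled at all times (0.3340 M⁻¹)
    LE + Q → G + L + X (106.2 M⁻¹ h⁻¹)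
    E + Q → G (0.009072 M⁻¹ h⁻¹)
    L + G → Ez + G (0.1746 M⁻¹ h⁻¹)

Thursday's flask shows what the tail is: with the step from E + Q to G taken away it reaches 61.4% instead of 87.3%, a loss of 26 percentage points. The tail constant of 0.00925 M⁻¹ h⁻¹ carries over to Wednesday's flask, which has Saturday's E and Q. Saturday's rate at two percent turned is 0.0501 M h⁻¹. Scaling its part above the tail rate by the L charges and adding the tail rate back gives 0.0294 M h⁻¹ for Wednesday's flask, against the simulated 0.029 M h⁻¹.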